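**A straight fall.** In a one-step world the substrate loses a fixed share per hour and you count half-lives. In these runs the solid substrate falls by a nearly fixed amount per hour instead, so count that.

| flask | solid substrate | acid | remark | time |
|---|---|---|---|---|
| violet | 20 mM | 0.028 mM | run made earlier |  |
| amber | 20 mM | 0.044 mM | run made earlier |  |
| grey | 30 mM | 0.020 mM | run made earlier |  |
| flask | 20 mM | 0.0200 mM |  | 25 h |

| run | time / h | solid substrate / % | target / % |
|---|---|---|---|
| violet | 2.00 | 95 | 1 |
| violet | 5.00 | 83 | 10 |
| violet | 10.0 | 63 | 29 |
| violet | 15.0 | 46 | 44 |
| amber | 4.00 | 82 | 10 |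
| amber | 8.00 | 72 | 26 |
| amber | 12.0 | 55 | 34 |
| amber | 15.0 | 38 | 50 |
| grey | 1.33 | 100 | 0 |
| grey | 3.00 | 93 | 4 |
| grey | 6.00 | 83 | 11 |
| grey | 15.0 | 62 | 27 |

(scatter of a reading: 2 percentage points)

1. part of the solid substrate that has reacted (what has only dissolved counts as not reacted) at 25 h
2. pH of the solution at 25 h

- acid is the free proton; pH is minus the decimal logarithm of its molar concentration
- solid substrate is a solid; its amount is given per volume of the solution
- at the start none of the solid substrate is in solution
- what has only dissolved of solid substrate counts as not reacted

**The feed.** Violet's readings give 0.754 mM/h. This is the feed rate, the amount of solid lost per hour, a zero-order rate. Amber gives 0.800 mM/h, and grey, at your flask's [acid], gives 0.775 mM/h.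

**On arrival.** At violet's feed I reckon that your flask's 20 mM of solid empties in 26.5 h, so at 25 h I expect 5.77% of it left. Violet's last reading shows 10.0% gone from the solid but not seen as target. I count that much as still dissolved and reckon 84.2% reacted. The readings carry no pH, so I reckon none.

**Not to touch.** Add no solid and keep the reading time: the emptying time exceeds it by just 1.50 h.

**The result.** The forecast gives 63% (54% to 71%) and pH 4.7, with target forming at “then about 0.5 mM/h as the solid shrinks”, and its figure lies below my 84.2%. The flask gives 89.3% reacted and pH 3.98.

    starting material + acid → weak acid + acid + target (k = 11000 /M/h)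
    weak acid ⇌ conjugate base + acid, settled at all times (K = 5.00 × 10⁻⁷ M)
    starting material → weak acid + target (k = 0.00290 /h)
    solid substrate ⇌ starting material, rate k4*(cs4 - [starting material]) while solid is left; crystals form when [starting material] > cs4 (solubility = 6.70 mM, k = 0.130 /h)
    target → over-reaction product (k = 0.0170 /h)

**Feed again.** At 25.0 h your flask holds 7.28% as solid and 3.44% as dissolved starting material, so its solid went at 0.742 mM/h on average, against the feed of 0.754 mM/h. A neighbour flask with 12 mM of solid has, at that same feed, an emptying time of 15.9 h, shorter than 25 h. At 25.0 h that neighbour has 0% of its charge left as solid substrate or starting material, with >99.9% reacted.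

The data stem from a simulated flask for an exercise; noise was put on by code.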